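The readings were generated by integration with made-up constants; the scatter is artificial.

Answer two questions about this flask.

| flask | substrate | enzyme | added ligand | remark | time |
|---|---|---|---|---|---|
| larch | 0.050 M | 0.01 mol% | 18 µM | the very flask that is asked about, followed so far |  |
| oak | 0.050 M | 0.0067 mol% | 18 µM | run made earlier |  |
| flask | 0.050 M | 0.01 mol% | 18 µM |  | 15 min |

| run | time / min | product / % | substrate / % |
|---|---|---|---|
| larch | 0.417 | 0 | 97.0 |
| larch | 1.00 | 3.2 | 99.1 |
| larch | 2.00 | 7.0 | 91.9 |
| larch | 3.00 | 10.0 | 90.7 |
| oak | 0.833 | 3.8 | 97.9 |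
| oak | 2.00 | 5.3 | 95.7 |
| oak | 4.00 | 9.9 | 90.8 |
| oak | 6.00 | 12.7 | 86.1 |

(each reading ± 1 percentage point)

1. product present at 15 min, in percent of the substrate charged
2. substrate present at 15 min, in percent of the substrate charged

Treat the substrate loss as pseudo-first-order, with a rate in proportion to the enzyme loading. Then carry one quantity, the loading half-time: the time in which substrate falls to half at a given loading, scaled from a run by the ratio of loadings. My reckoning from the last oak reading, 12.7 % product at 6.00 min, gives 20.5 min. The last larch reading gives 19.7 min, and a scatter of 1 percentage point on 10.0 % covers that gap. So I expect 39.8 % product and 60.2 % substrate in this flask.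

The forecast says 37 % product and 63 % substrate, “Allowing for some catalyst decay”, so it stands lower in product than my reckoning.

The flask gives 38.9 % product and 61.1 % substrate.

    substrate + enzyme → product + enzyme, rate k1*[substrate]*[enzyme]/(1 + ([substrate]/Km1) + ([substrate]/Ksi1)^2) (46.0 mM, 28.0 mM, k = 1.00 × 10⁵ M⁻¹ min⁻¹)
    2 enzyme → spent catalyst (k = 55000 M⁻¹ min⁻¹)
    enzyme + added ligand ⇌ idle complex, settled at all times (K = 80000 M⁻¹)
    2 enzyme ⇌ resting dimer, settled at all times (K = 78000 M⁻¹)

In this flask, from 1.50 min to 15.0 min, enzyme falls from 35.0 % to 17.4 % of the catalyst charged. Over the same time the denominator of the rate law falls from 4.89 to 2.85. Now take the neighbour with 0.017 mol% enzyme. Its loading half-time is 12.1 min, which puts product at 57.7 % after 15 min. That neighbour gives 55.3 % product and 44.7 % substrate.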